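Labdane numbering (C1–C20) is used for every compound.

**Plan**

1. Cuts: C8=C17 (ketone methylenation), C12–C13 (B-alkyl Suzuki coupling with 3-bromobutenolide) and C11=C12 (lactol Wittig) strip the side chain back to a C20–O–C11(=O) γ-lactone. C5–C10 and C8–C9 are then cut together (intramolecular Diels–Alder), followed by C1–C10 (B-alkyl Suzuki), C5=C6 (Wittig) and C3–C4 (malonate allylation).
2. Enabling feature: quaternary C10 with its oxygenated C20, and C9 with C11, are the β- and α-carbons of a 4-alkylbutenolide. C8 (sp2 in the target) can enter as the oxygen-bearing end of a diene C5=C6–C7=C8, and C1–C4 is a four-atom tether, so rings A and B can close in one cycloaddition.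
3. Forward order: the chain grows from C4, and the dienol ether is made before the butenolide is attached, because TBSOTf/Et3N would turn a butenolide into a silyloxyfuran. Rings A and B form in step 8, the lactone ring is opened, the side-chain butenolide is coupled on, and C17 comes last.
4. The C8 ketone is unveiled only after C11 has become CH2, so no β-keto lactone forms. The side-chain butenolide arrives with its double bond in place, so no alkene isomerisation is needed next to the exocyclic methylene.
5. Stereochemistry: C4 comes from enzymatic desymmetrisation of a prochiral malonate. C5, C9, C10 and the transient C8 come from the endo transition state under control of C4, and no later step touches them.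

Key step: step 8

Assumption: the esterase is taken to give the (S)-half-ester 4, as with the closely related 2-ethyl-, 2-propyl- and 2-butyl-2-methylmalonates, with its optical purity raised by crystallising the salt with an enantiopure amine; if the enzyme preferred the other ester group, reducing the ester of the carboxylate salt instead of the acid (LiBH4, then esterification) would lead into the same (S) series.

**Route**

Step 1
Reactants: 1 dimethyl 2-methylmalonate; 2 allyl bromide
Product: 3 dimethyl 2-allyl-2-methylmalonate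
Conditions: NaH, THF, 0 °C to rt
Reagents that add atoms: none
Why: Malonic ester alkylation, in which the sodium enolate of 1 displaces bromide from the unhindered allylic halide (SN2) and cannot over-alkylate; C4 is still prochiral.

Step 2
Reactants: 3 dimethyl 2-allyl-2-methylmalonate
Product: 4 (S)-2-(methoxycarbonyl)-2-methylpent-4-enoic acid
Conditions: pig liver esterase, KH2PO4/K2HPO4 buffer pH 7.5, rt, pH-stat (1 M NaOH); then 1 M HCl
Reagents that add atoms: water, SMILES O
Why: Enzymatic desymmetrisation of a prochiral 2-alkyl-2-methylmalonate, in which the esterase cleaves one enantiotopic ester and stops at the half-ester because the carboxylate is no longer a substrate; this sets C4 as (S), the only stereocentre brought in from outside.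

Step 3
Reactants: 4 (S)-2-(methoxycarbonyl)-2-methylpent-4-enoic acid
Product: 6 methyl (S)-2-formyl-2-methylpent-4-enoate, via acid chloride 5 (not isolated)
Conditions: (COCl)2, DMF (cat.), CH2Cl2, 0 °C to rt, concentrate; LiAlH(Ot-Bu)3, THF, −78 °C
Reagents that add atoms: none
Why: Acyl chloride formation followed by reduction with the bulky hydride LiAlH(Ot-Bu)3, which at −78 °C attacks an acyl chloride much faster than the aldehyde, ester or alkene; quaternary C4 cannot epimerise.

Step 4
Reactants: 6 methyl (S)-2-formyl-2-methylpent-4-enoate; 7 [2-(1,3-dioxolan-2-yl)ethyl]triphenylphosphonium bromide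
Product: 9 methyl (2S,3Z)-2-allyl-5-(1,3-dioxolan-2-yl)-2-methylpent-3-enoate, via phosphorus ylide 8 (not isolated)
Conditions: 7, KN(SiMe3)2, THF, −78 to 0 °C; then 6, −78 °C to rt
Reagents that add atoms: none
Why: Wittig olefination with a non-stabilised ylide, fast even on a neopentyl aldehyde, adds C6–C8 at once with C8 masked as an acetal; the favoured Z geometry does not matter because the double bond is moved in the next step.

Step 5
Reactants: 9 methyl (2S,3Z)-2-allyl-5-(1,3-dioxolan-2-yl)-2-methylpent-3-enoate
Product: 11 methyl (2S,4E)-2-allyl-2-methyl-6-oxohex-4-enoate, via skipped enal 10 (not isolated)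
Conditions: 1 M HCl, THF, 40 °C; then DBU (5 mol %), CH2Cl2, rt
Reagents that add atoms: water, SMILES O
Why: Acetal hydrolysis gives the β,γ-unsaturated aldehyde, whose doubly activated C7 hydrogens let catalytic base equilibrate it through the dienolate to the conjugated E-enal, the thermodynamic isomer.

Step 6
Reactants: 11 methyl (2S,4E)-2-allyl-2-methyl-6-oxohex-4-enoate
Product: 12 methyl (2S,3E,5E)-2-allyl-6-(tert-butyldimethylsilyloxy)-2-methylhexa-3,5-dienoate
Conditions: TBSOTf, Et3N, CH2Cl2, −78 to 0 °C
Reagents that add atoms: tert-butyldimethylsilyl triflate, SMILES CC(C)(C)[Si](C)(C)OS(=O)(=O)C(F)(F)F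
Why: Soft enolisation of an enal (O-silylation, then γ-deprotonation at C5) gives the 1-silyloxydiene; the s-trans enal gives the E enol ether, strain against quaternary C4 makes the new C5=C6 bond E, and no butenolide is yet present to compete for the silylating agent.

Step 7
Reactants: 12 methyl (2S,3E,5E)-2-allyl-6-(tert-butyldimethylsilyloxy)-2-methylhexa-3,5-dienoate; 13 4-bromofuran-2(5H)-one
Product: 15 methyl (2S,3E,5E)-6-(tert-butyldimethylsilyloxy)-2-methyl-2-[3-(5-oxo-2,5-dihydrofuran-3-yl)propyl]hexa-3,5-dienoate, via B-alkyl-9-BBN 14 (not isolated)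
Conditions: 9-BBN-H, THF, 0 °C to rt; then 13, PdCl2(dppf) (5 mol %), AsPh3, aq. K3PO4, DMF, rt
Reagents that add atoms: none
Why: Hydroboration/B-alkyl Suzuki–Miyaura coupling, in which 9-BBN-H adds anti-Markovnikov to the monosubstituted alkene far faster than to the conjugated 1,2-disubstituted diene and the β-bromo-enoate adds readily to zerovalent palladium; C1–C10 therefore forms at rt under a mild base that the TBS dienol ether should tolerate.

Step 8
Reactants: 15 methyl (2S,3E,5E)-6-(tert-butyldimethylsilyloxy)-2-methyl-2-[3-(5-oxo-2,5-dihydrofuran-3-yl)propyl]hexa-3,5-dienoate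
Product: 16 methyl 8β-(tert-butyldimethylsilyloxy)-11-oxo-11,20-epoxy-12,13,14,15,16,17-hexanorlabd-6-en-19-oate (trans-decalin with 5α-H and 10β-CH2O; γ-lactone C20–O–C11(=O) cis-fused on C9–C10 with 9α-H; 4α-CH3 and 4β-CO2CH3)
Conditions: toluene (0.01 M), BHT, base-washed sealed tube, 180 °C
Reagents that add atoms: none
Why: Thermal, concerted but asynchronous suprafacial [4+2] cycloaddition, a type 1 intramolecular Diels–Alder reaction of a 1,7,9-decatriene, whose closest known relatives are thermal cyclisations of trienes carrying a cyclic unsaturated lactone as dienophile to angularly substituted trans-decalins. Ring B is the new cyclohexene (bonds C5–C10 and C8–C9, C6=C7 left over), and ring A closes at the same time as a six-membered carbocycle over the four-atom tether C1–C4, which adopts a chair. The oxygen on C8 makes C5 the nucleophilic diene terminus and the lactone carbonyl makes C10 the electrophilic dienophile carbon, so polarity and tether demand the same regiochemistry, and since neither C4 nor the oxygen carries hydrogen no 1,5-hydrogen shift can drain the diene. C9 and C10 follow from suprafacial addition to the ring-locked dienophile (C11 cis to C20), while C5 and C8 follow from the E,E-diene reacting endo: the lactone, whose carbonyl is trans to the tether, lies under C6–C7, which places 5-H anti to C20 (trans fusion) and the silyloxy group on the β face. The diene face is selected by C4, because in the chair-like tether the flat ester (smaller A value) rather than the methyl group takes the axial site syn to C20, and with (S)-C4 this gives the 5α-H, 9α-H, 10β series of the target. The step therefore needs endo and facial selectivity; both wrong modes give diastereomers, not the enantiomer, so chromatography should restore a single isomer without loss of optical purity.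

Step 9
Reactants: 16 tricyclic lactone with C6=C7
Product: 17 methyl 8β-(tert-butyldimethylsilyloxy)-11-oxo-11,20-epoxy-12,13,14,15,16,17-hexanorlabdan-19-oate
Conditions: H2 (1 atm), Pd/C, EtOAc, rt
Reagents that add atoms: none
Why: Heterogeneous hydrogenation of the only C=C bond (disubstituted C6=C7) creates no stereocentre and leaves lactone, ester and silyl ether alone.

Step 10
Reactants: 17 saturated tricyclic lactone
Product: 18 methyl 8β-(tert-butyldimethylsilyloxy)-11-hydroxy-11,20-epoxy-12,13,14,15,16,17-hexanorlabdan-19-oate (lactol, C11 epimers)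
Conditions: i-Bu2AlH (1.1 equiv), CH2Cl2, −78 °C; aq. potassium sodium tartrate
Reagents that add atoms: none
Why: Partial reduction of a γ-lactone with one equivalent of i-Bu2AlH at −78 °C stops at the stable aluminium lactolate, while the axial neopentyl C19 methyl ester is much more hindered and should be left.

Step 11
Reactants: 18 lactol
Product: 20 methyl 20-acetoxy-8β-(tert-butyldimethylsilyloxy)-13,14,15,16,17-pentanorlabd-11-en-19-oate, via hydroxy ester 19 (not isolated)
Conditions: Ph3PCH3Br (4 equiv), KN(SiMe3)2 (3.8 equiv), THF, 0 °C; 18, −20 to 0 °C; pH 7 work-up; crude, Ac2O, DMAP, pyridine, CH2Cl2, 0 °C to rt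
Reagents that add atoms: methyltriphenylphosphonium bromide, SMILES C[P+](c1ccccc1)(c1ccccc1)c1ccccc1.[Br-]; acetic anhydride, SMILES CC(=O)OC(C)=O
Why: Wittig methylenation of the lactol through its hydroxy-aldehyde tautomer adds C12 and frees the C20 hydroxyl, which is acetylated at once (DMAP-catalysed acylation) before it can close onto the syn-axial C19 ester; a slight deficit of base keeps free alkoxide low, and the equatorial C9 substituent is the stable epimer.

Step 12
Reactants: 21 furan-2(5H)-one
Product: 23 3-bromofuran-2(5H)-one, via dibromolactone 22 (not isolated)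
Conditions: Br2, CH2Cl2, 0 °C to reflux; then Et3N, 0 °C
Reagents that add atoms: bromine, SMILES BrBr
Why: Bromine addition to the butenolide followed by E1cB loss of HBr (acidic C3 hydrogen, C4 bromide) is the standard route to the α-bromobutenolide.

Step 13
Reactants: 20 vinyl acetate; 23 3-bromofuran-2(5H)-one
Product: 25 methyl 20-acetoxy-8β-(tert-butyldimethylsilyloxy)-17-norlabd-13-en-16,15-olid-19-oate, via B-alkyl-9-BBN 24 (not isolated)
Conditions: 9-BBN-H, THF, rt to 50 °C; then 23, PdCl2(dppf) (5 mol %), AsPh3, aq. K3PO4, DMF, rt to 40 °C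
Reagents that add atoms: none
Why: The same hydroboration/B-alkyl Suzuki–Miyaura sequence, on the only alkene of 20 and an α-bromo-enoate of the kind used in couplings of α-halo enones, forms C12–C13 and brings in the butenolide with its double bond already endocyclic.

Step 14
Reactants: 25 silyl ether
Product: 26 methyl 20-acetoxy-8β-hydroxy-17-norlabd-13-en-16,15-olid-19-oate
Conditions: 48% aq. HF, MeCN, rt
Reagents that add atoms: none
Why: Acidic fluoride cleavage of a secondary TBS ether, to which acetate, methyl ester and butenolide are stable.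

Step 15
Reactants: 26 C8 alcohol
Product: 27 methyl 20-acetoxy-8-oxo-17-norlabd-13-en-16,15-olid-19-oate
Conditions: Dess–Martin periodinane, CH2Cl2, 0 °C to rt
Reagents that add atoms: none
Why: Dess–Martin oxidation under neutral conditions; with C11 now a CH2 group the ketone is an ordinary one, and C9 keeps its equatorial, more stable side chain.

Step 16
Reactants: 27 C8 ketone
Product: 28 methyl (4S,5R,9S,10S)-20-acetoxylabda-8(17),13-dien-16,15-olid-19-oate (target)
Conditions: Zn, CH2Br2, TiCl4, THF (reagent aged at 5 °C); 27, CH2Cl2, 0 °C to rt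
Reagents that add atoms: dibromomethane, SMILES BrCBr
Why: Takai–Lombardo methylenation, in which the non-basic gem-dizinc/titanium reagent attacks ketones but not esters or lactones, so C9 should not epimerise and butenolide, acetate and methyl ester should persist.

**Compound list**

1 | dimethyl 2-methylmalonate | COC(=O)C(C)C(=O)OC | starting material
2 | allyl bromide | C=CCBr | starting material
3 | dimethyl 2-allyl-2-methylmalonate | C=CCC(C)(C(=O)OC)C(=O)OC | intermediate
4 | (S)-2-(methoxycarbonyl)-2-methylpent-4-enoic acid | C=CC[C@](C(=O)O)(C)C(=O)OC | intermediate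
5 | methyl (R)-2-(chlorocarbonyl)-2-methylpent-4-enoate | C=CC[C@](C(=O)Cl)(C)C(=O)OC | intermediate
6 | methyl (S)-2-formyl-2-methylpent-4-enoate | C=CC[C@](C=O)(C)C(=O)OC | intermediate
7 | [2-(1,3-dioxolan-2-yl)ethyl]triphenylphosphonium bromide | [Br-].c1ccccc1[P+](CCC1OCCO1)(c1ccccc1)c1ccccc1 | starting material
8 | [2-(1,3-dioxolan-2-yl)ethylidene]triphenylphosphorane | c1ccccc1P(=CCC1OCCO1)(c1ccccc1)c1ccccc1 | intermediate
9 | methyl (2S,3Z)-2-allyl-5-(1,3-dioxolan-2-yl)-2-methylpent-3-enoate | C=CC[C@](/C=C\CC1OCCO1)(C)C(=O)OC | intermediate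
10 | methyl (2S,3Z)-2-allyl-2-methyl-6-oxohex-3-enoate | C=CC[C@](/C=C\CC=O)(C)C(=O)OC | intermediate
11 | methyl (2S,4E)-2-allyl-2-methyl-6-oxohex-4-enoate | C=CC[C@](C/C=C/C=O)(C)C(=O)OC | intermediate
12 | methyl (2S,3E,5E)-2-allyl-6-(tert-butyldimethylsilyloxy)-2-methylhexa-3,5-dienoate | C=CC[C@](/C=C/C=C/O[Si](C)(C)C(C)(C)C)(C)C(=O)OC | intermediate
13 | 4-bromofuran-2(5H)-one | O=C1OCC(Br)=C1 | starting material
14 | C1-(9-borabicyclo[3.3.1]nonan-9-yl) adduct of 12 | B1(CCC[C@](/C=C/C=C/O[Si](C)(C)C(C)(C)C)(C)C(=O)OC)C2CCCC1CCC2 | intermediate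
15 | butenolide silyloxydiene triene (Diels–Alder precursor) | O=C1OCC(CCC[C@](/C=C/C=C/O[Si](C)(C)C(C)(C)C)(C)C(=O)OC)=C1 | intermediate
16 | tricyclic lactone, 8β-OTBS, C6=C7 (Diels–Alder product) | CC(C)(C)[Si](C)(C)O[C@H]1C=C[C@@H]2[C@](COC3=O)(CCC[C@]2(C)C(=O)OC)[C@H]13 | intermediate
17 | saturated tricyclic lactone | CC(C)(C)[Si](C)(C)O[C@H]1CC[C@@H]2[C@](COC3=O)(CCC[C@]2(C)C(=O)OC)[C@H]13 | intermediate
18 | lactol (C11 epimers) | CC(C)(C)[Si](C)(C)O[C@H]1CC[C@@H]2[C@](COC3O)(CCC[C@]2(C)C(=O)OC)[C@H]13 | intermediate
19 | C9-vinyl 20-hydroxy 19-methyl ester | CC(C)(C)[Si](C)(C)O[C@H]1CC[C@@H]2[C@](CO)(CCC[C@]2(C)C(=O)OC)[C@H]1C=C | intermediate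
20 | C9-vinyl 20-acetate | CC(C)(C)[Si](C)(C)O[C@H]1CC[C@@H]2[C@](COC(C)=O)(CCC[C@]2(C)C(=O)OC)[C@H]1C=C | intermediate
21 | furan-2(5H)-one | O=C1OCC=C1 | starting material
22 | 3,4-dibromodihydrofuran-2(3H)-one (racemic trans) | O=C1OCC(Br)C1Br | intermediate
23 | 3-bromofuran-2(5H)-one | O=C1OCC=C1Br | intermediate
24 | C12-(9-borabicyclo[3.3.1]nonan-9-yl) adduct of 20 | CC(C)(C)[Si](C)(C)O[C@H]1CC[C@@H]2[C@](COC(C)=O)(CCC[C@]2(C)C(=O)OC)[C@H]1CCB1C2CCCC1CCC2 | intermediate
25 | 8β-OTBS 17-nor butenolide | CC(C)(C)[Si](C)(C)O[C@H]1CC[C@@H]2[C@](COC(C)=O)(CCC[C@]2(C)C(=O)OC)[C@H]1CCC1=CCOC1=O | intermediate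
26 | 8β-hydroxy 17-nor butenolide | O[C@H]1CC[C@@H]2[C@](COC(C)=O)(CCC[C@]2(C)C(=O)OC)[C@H]1CCC1=CCOC1=O | intermediate
27 | 8-oxo 17-nor butenolide | O=C1CC[C@@H]2[C@](COC(C)=O)(CCC[C@]2(C)C(=O)OC)[C@H]1CCC1=CCOC1=O | intermediate
28 | methyl (4S,5R,9S,10S)-20-acetoxylabda-8(17),13-dien-16,15-olid-19-oate | C=C1CC[C@@H]2[C@](COC(C)=O)(CCC[C@]2(C)C(=O)OC)[C@H]1CCC1=CCOC1=O | target

**Step count**

Total steps: 16. Longest linear sequence: 15 (steps 1–11 and 13–16). Step 12 is a one-step side branch.

**The three steps most likely to fail**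

**Step 8.** The cycloaddition must join neopentyl C5 to fully substituted C10. It may therefore be too slow below the temperature at which the dienol ether degrades. At that temperature the discrimination between endo and exo modes, and between the two diene faces (ester versus methyl axial), may be weak.

The fallback adds a second, removable activating group. It sets out from 12 (through borane 14) and returns at 16.
- Coupling of 14 with commercial 3,4-dibromofuran-2(5H)-one (O=C1OCC(Br)=C1Br), which reacts selectively at C4 under palladium catalysis, would give the α-bromobutenolide triene F1.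
- The halogen lowers the dienophile LUMO. Because C8–C9 lags behind C5–C10 in the asynchronous transition state, it should cost little sterically. The cycloaddition to the C9-bromo adduct F2 should then run at a clearly lower temperature with sharper endo and facial discrimination.
- Radical debromination (n-Bu3SnH, AIBN, benzene, 80 °C) gives 16. Zinc is avoided because it would expel the β-silyloxy group. The cis lactone fusion dictates the C9 configuration.

**Step 11.** Once C20–O is freed it sits 1,3-diaxial to C19. Under the basic Wittig conditions it may close to the six-membered 19,20-lactone with loss of methanol. Base-induced loss of silanol from the β-silyloxy aldehyde tautomer is a second drain.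

The fallback masks C19 as a carboxylate, which an alkoxide cannot attack. It sets out from 17 and returns at 20.
- SN2 demethylation (LiI, pyridine, reflux) gives the lactone acid F3.
- i-Bu2AlH (2.2 equiv, −78 °C) gives the lactol acid F4.
- Excess Ph3P=CH2 gives the potassium hydroxy-carboxylate F5.
- F5 is quenched in the same flask with Ac2O; aqueous NaHCO3 then hydrolyses the mixed anhydride and gives the acetoxy acid F6.
- Me3SiCHN2 in toluene/MeOH re-forms the methyl ester, giving 20.

**Step 16.** The low-valent zinc/titanium mixture may attack the conjugated lactone. Alternatively, addition to the C8 ketone, which is flanked by axial C20, may be too slow.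

The fallback carries the butenolide masked as an α-phenylthio lactone through an ordinary Wittig methylenation. It sets out from 20 (through borane 24) and returns at 28.
- Oxidation of 24 with NaBO3·4H2O gives the primary alcohol F7, and I2/PPh3/imidazole gives the iodide F8.
- α-Bromo-γ-butyrolactone with PhSH/Et3N gives 3-(phenylthio)dihydrofuran-2(3H)-one F9. Its sodium enolate (NaH, THF/DMPU) is alkylated by F8 to the sulfide lactone F10 (C13 epimers).
- Aqueous HF gives the alcohol F11, Dess–Martin periodinane gives the ketone F12, and Ph3P=CH2 (slight excess, 0 °C) gives the exocyclic alkene F13.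
- mCPBA (1 equiv, −78 °C) gives the sulfoxide F14. Its thermal syn elimination in refluxing toluene should place the double bond inside the lactone ring and deliver 28.

**Further compounds**
F1 | step 8 | methyl (2S,3E,5E)-2-[3-(4-bromo-5-oxo-2,5-dihydrofuran-3-yl)propyl]-6-(tert-butyldimethylsilyloxy)-2-methylhexa-3,5-dienoate | O=C1OCC(CCC[C@](/C=C/C=C/O[Si](C)(C)C(C)(C)C)(C)C(=O)OC)=C1Br
F2 | step 8 | 9α-bromo analogue of tricyclic lactone 16 | CC(C)(C)[Si](C)(C)O[C@H]1C=C[C@@H]2[C@](COC3=O)(CCC[C@]2(C)C(=O)OC)[C@]13Br
F3 | step 11 | 19-carboxylic acid of lactone 17 | CC(C)(C)[Si](C)(C)O[C@H]1CC[C@@H]2[C@](COC3=O)(CCC[C@]2(C)C(=O)O)[C@H]13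
F4 | step 11 | 19-carboxylic acid of lactol 18 (C11 epimers) | CC(C)(C)[Si](C)(C)O[C@H]1CC[C@@H]2[C@](COC3O)(CCC[C@]2(C)C(=O)O)[C@H]13
F5 | step 11 | potassium 20-hydroxy-8β-(tert-butyldimethylsilyloxy)-13,14,15,16,17-pentanorlabd-11-en-19-oate | [K+].CC(C)(C)[Si](C)(C)O[C@H]1CC[C@@H]2[C@](CO)(CCC[C@]2(C)C(=O)[O-])[C@H]1C=C
F6 | step 11 | 20-acetoxy-8β-(tert-butyldimethylsilyloxy)-13,14,15,16,17-pentanorlabd-11-en-19-oic acid | CC(C)(C)[Si](C)(C)O[C@H]1CC[C@@H]2[C@](COC(C)=O)(CCC[C@]2(C)C(=O)O)[C@H]1C=C
F7 | step 16 | C12 primary alcohol from 20 | CC(C)(C)[Si](C)(C)O[C@H]1CC[C@@H]2[C@](COC(C)=O)(CCC[C@]2(C)C(=O)OC)[C@H]1CCO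
F8 | step 16 | C12 primary iodide | CC(C)(C)[Si](C)(C)O[C@H]1CC[C@@H]2[C@](COC(C)=O)(CCC[C@]2(C)C(=O)OC)[C@H]1CCI
F9 | step 16 | 3-(phenylthio)dihydrofuran-2(3H)-one | O=C1OCCC1Sc1ccccc1
F10 | step 16 | 13-phenylthio 16,15-lactone with 8β-OTBS (C13 epimers) | CC(C)(C)[Si](C)(C)O[C@H]1CC[C@@H]2[C@](COC(C)=O)(CCC[C@]2(C)C(=O)OC)[C@H]1CCC1(Sc2ccccc2)CCOC1=O
F11 | step 16 | 13-phenylthio lactone with 8β-OH | O[C@H]1CC[C@@H]2[C@](COC(C)=O)(CCC[C@]2(C)C(=O)OC)[C@H]1CCC1(Sc2ccccc2)CCOC1=O
F12 | step 16 | 13-phenylthio lactone with 8-oxo group | O=C1CC[C@@H]2[C@](COC(C)=O)(CCC[C@]2(C)C(=O)OC)[C@H]1CCC1(Sc2ccccc2)CCOC1=O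
F13 | step 16 | 13-phenylthio lactone with 8(17)-methylene | C=C1CC[C@@H]2[C@](COC(C)=O)(CCC[C@]2(C)C(=O)OC)[C@H]1CCC1(Sc2ccccc2)CCOC1=O
F14 | step 16 | 13-phenylsulfinyl lactone with 8(17)-methylene | C=C1CC[C@@H]2[C@](COC(C)=O)(CCC[C@]2(C)C(=O)OC)[C@H]1CCC1(S(=O)c2ccccc2)CCOC1=O
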